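In the first minutes of Friday's run the open intermediate climbed steadily, reaching 4.9% after 3.00 min, yet at 15.0 min open intermediate and target together stood at 11.3%, though reagent had been charged equal to substrate.

| setting | Friday's | dusk | winter | summer | spring |
|---|---|---|---|---|---|
| substrate | 0.071 M | 0.071 M | 0.071 M | 0.071 M | 0.071 M |
| partner | 0.21 M | 0.106 M | 0.106 M | 0.106 M | 0.106 M |
| reagent | 0.071 M | 0.0710 M | 0.0710 M | 0.0710 M | 0.0710 M |
| temperature | 120 °C | 120 °C | 90 °C | 60 °C | 150 °C |
| remark | run made earlier |  |  |  |  |
| time |  | 2.5 h | 2.5 h | 2.5 h | 2.5 h |

Friday's run (percent of the substrate charged)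

| time / min | open intermediate / % | target / % |
|---|---|---|
| 1.33 | 2.2 | 0 |
| 3.00 | 4.9 | 0 |
| 6.00 | 8.2 | 0.5 |
| 15.0 | 9.5 | 1.8 |

(readings scatter by 0.5 percentage points)

- which flask leads in amount of open intermediate, in percent of the substrate charged ("all alike" within 1.5 percentage points) (dusk / winter / summer / spring / all alike)
- how much open intermediate is there at the end, in percent of the substrate charged: dusk
- how much open intermediate is there at the end, in percent of the substrate charged: winter
- how much open intermediate is there at the end, in percent of the substrate charged: summer
- how much open intermediate is there at the end, in percent of the substrate charged: spring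

- the analysis behind the earlier runs scatters by 0.5 percentage points, standard deviation
- the earlier runs do not show what temperature does; that part of a forecast is a guess

I read that stall as reagent being taken by the partner, pseudo-first-order in partner, so that the rise fades over the reagent's lifetime. Dividing the turned amount by the early slope gives that lifetime on Friday's partner charge, and I scaled it inversely with partner. The number I carried is N, the reagent lifetimes that fit into a flask's time, and a fraction of about exp(−N) of the reagent should remain. Working in logarithms, I guessed that each temperature step moves log N by 0.7, and I left the ceiling below unchanged with temperature, which was a guess too.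

lifetime, Friday's = 6.92 min

N, dusk = 2.5 h × 0.106 M / (0.21 M × 6.92 min) = 10.9

N, winter = 2.18; summer = 0.436; spring = 54.8

With partner halved, I expected the ceiling of turned substrate to rise to 22.4%, and the ceiling times 1 − exp(−N), with the drain to target set aside, gave me 19.9% open intermediate for winter and 7.92% for summer. For dusk and spring, N stands far above one, so I expected the end to hang on the drain to target, and for those two flasks one number was not enough.

The forecast, reading “a fast reversible step”, named winter too, but with 4.7% for dusk, 6.5% for winter, 2.5% for summer and 2.7% for spring, so for winter it stood below my figure.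

The flasks gave 1.44% for dusk, 19.8% for winter, 9.77% for summer and 0% for spring, and winter led.

    2 open intermediate → homo product (k = 6.40 × 10⁻⁴ M⁻¹ s⁻¹, Ea = 77.0 kJ mol⁻¹)
    target → over-reaction product (k = 4.00 × 10⁻⁷ s⁻¹, Ea = 123 kJ mol⁻¹)
    open intermediate + second intermediate → target (k = 0.00130 M⁻¹ s⁻¹, Ea = 68.0 kJ mol⁻¹)
    reagent + partner → second intermediate (k = 0.00180 M⁻¹ s⁻¹, Ea = 84.0 kJ mol⁻¹)
    substrate + reagent → open intermediate (k = 0.00120 M⁻¹ s⁻¹, Ea = 63.0 kJ mol⁻¹)
    (constants at 90 °C)

Winter ended with 15.1% of its reagent against the 11.3% I had reckoned from N. The neighbouring flask is winter with substrate cut to 0.018 M; its partner, temperature and time are winter's, so I kept N at 2.18, and the ceiling, which I had scaled with partner, stayed at 22.4%. The same reckoning gives 11.3% of the reagent left and 19.9% open intermediate. That flask ended with 25% of its reagent and 24.2% open intermediate.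

Readings and results come from a simulation on assumed constants, and the scatter is random.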